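Begin at the early times. The dusk run shows 85.2% free monomer at 0.250 h and 84.6% at 3.00 h, a shift of −0.6 percentage points against a scatter of 1 point. So turn the time first: by hand a slow reaction goes on, but these readings stand still, so take the mean of each run as its plateau.

| flask | free monomer | transfer agent | initiator | remark | time |
|---|---|---|---|---|---|
| dawn | 18 mM | 0.39 mM | 0.53 mM | run made earlier |  |
| dusk | 29 mM | 0.39 mM | 0.53 mM | run made earlier |  |
| noon | 13 mM | 0.20 mM | 0.53 mM | run made earlier |  |
| flask | 13 mM | 0.390 mM | 0.53 mM |  | 2.5 h |

| run | time / h | monomer in chains / % | free monomer / % |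
|---|---|---|---|
| dawn | 0.833 | 19.6 | 78.3 |
| dawn | 1.50 | 22.1 | 77.9 |
| dawn | 2.50 | 18.9 | 78.8 |
| dawn | 3.00 | 20.4 | 79.0 |
| dusk | 0.250 | 14.4 | 85.2 |
| dusk | 0.500 | 15.3 | 83.2 |
| dusk | 1.33 | 15.7 | 83.9 |
| dusk | 3.00 | 15.0 | 84.6 |
| noon | 0.833 | 38.4 | 63.2 |
| noon | 1.50 | 39.1 | 60.0 |
| noon | 2.50 | 37.7 | 60.1 |
| noon | 3.00 | 36.8 | 61.4 |

(readings scatter by 1 percentage point)

- the average divides the monomer in chains by the number of chains begun, living and dead together
- the earlier runs do not show the number of chains; that part of a forecast is a guess

- average number of monomer units in a chain (chains begun, living or dead) at 2.5 h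
- part of the free monomer that has reacted at 2.5 h

Work with the fraction left, not the fraction made. If consumption is first order in free monomer while it runs, the logarithm of charged over left measures how long it ran; take its reciprocal to rise straight with [free monomer], with [transfer agent] and [initiator] held.

Turn [free monomer]: the dawn run reads 0.242 at 18 mM, and the dusk run reads 0.172 at 29 mM. Turn [transfer agent]: the noon run, with half the flask's charge, reads 0.491. Turn [initiator]: no run varies it, so assume the logarithm proportional to it, and guess one chain per initiator.

This flask differs from the dawn run in [free monomer], so carry the reciprocal straight through dusk and dawn down to 13 mM. The plateau logarithm, ln of charged over left at the plateau, 0.298, stands below the noon reading. It gives 25.7% reacted and 6.31 units per chain.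

The forecast says 25% and 4: “Chains are a guess”. Its conversion lies beside mine; its chain length lies below mine.

The flask gives 26.6% and 6.14.

    free monomer + initiator → living end + monomer in chains (k = 54.0 M⁻¹ min⁻¹)
    free monomer + living end → monomer in chains + living end, rate k2*[living end]*[free monomer] (k = 80.0 M⁻¹ min⁻¹)
    living end + transfer agent → dead chain (kL = 550 M⁻¹ min⁻¹)
    living end + free monomer → dead end (k = 6.20 M⁻¹ min⁻¹)

In this flask the initiator step had half its turnover done by 1.00 min, and initiator stood at 0% of its charge at 1.25 h. Propagation had half its turnover done by 0.102 h, living end then fell from 0.0647 mM at 0.250 h to 1.52 × 10⁻⁴ mM at 1.25 h, and free monomer held 73.4% from that time through 25.0 h. The plateau logarithm of this flask comes to 0.309 against my 0.298, and at 2.50 h its 0.319 mM dead chain, 0.211 mM dead end and 9.62 × 10⁻⁸ mM living end make 0.530 mM chains, against the forecast's 0.8 mM. For the neighbour with 0.21 mM initiator, scaling 0.298 gives 0.118, so 11.1% reacted; the computed flask gives 8.55%.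

All runs were generated by integration for substances that don't exist, noise included.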